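The earlier runs and the new flask were generated by integration with made-up constants, and the scatter is random.

**Two ceilings.** One unit of target costs one unit of partner and one of starting material, so partner is the limiting reagent in the south-west and south runs, and the south flask has the lower ceiling. Target can reach 75.0% of the starting material charged in the south-west run and 25.0% in the south run.

| flask | starting material | partner | target | time |
|---|---|---|---|---|
| north | 0.800 M | 1.20 M |  |  |
| south-west | 0.800 M | 0.600 M |  |  |
| east | 0.800 M | 1.20 M | 0.240 M |  |
| south | 2.40 M | 0.600 M |  | 15 min |

| north run: time / min | north run: [target] / M | south-west run: time / min | south-west run: [target] / M | east run: time / min | east run: [target] / M |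
|---|---|---|---|---|---|
| 0.67 | 0.007 | 0.67 | 0.007 | 0.67 | 0.258 |
| 2.0 | 0.071 | 2.0 | 0.052 | 2.0 | 0.307 |
| 3.9 | 0.197 | 3.9 | 0.141 | 3.9 | 0.439 |
| 6.1 | 0.308 | 6.1 | 0.226 | 6.1 | 0.550 |
| 8.8 | 0.423 | 8.8 | 0.305 | 8.8 | 0.670 |
| 12 | 0.527 | 12 | 0.381 | 12 | 0.778 |
| 15 | 0.607 | 15 | 0.425 | 15 | 0.840 |

(each reading ± 0.006 M)

- the exponent of [partner] in the starting rate at the charge of the north run (at the point where two percent of the starting material have become target)
- target in the south run at 15 min, as a share of the starting material charged

- Overall: starting material + partner -> target.
- Constant volume, constant temperature.
- The analysis sees a species whether free or bound.
- "The second partner" is partner.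
- An order is taken over about fifteen percent of the charge, up and down.

**Partner exponent.** The east run, less its added target, reads 75.0% of its starting material at 15 min against 75.9% in the north run, so I compare the north and south-west runs with no correction for target. Their slopes from 2.0 min to 6.1 min, set against the partner present midway through that stretch, give a reading of 0.394, my estimate of the exponent. The north run's early and late slopes, with that exponent taken out, give 0.560 as the exponent of starting material.

**Drain time.** The south-west run, after a lag of 0.890 min, consumes 0.0781 min⁻¹ of its partner charge. A rate falling as that power of the partner left empties the charge in the reciprocal of this rate divided by one minus the exponent. With the lag added, the south-west run gets 22.0 min as its drain time. The south run holds 2.99 times the starting material of that stretch midway through its drain, which raises the consumption to 0.144 min⁻¹ and shortens the drain time to 12.3 min.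

**Two endings.** The drain time of the south-west run is longer than 15 min, and the readings of that run are still climbing at 15 min, where they stand at 53.1% of its starting material. The drain time of the south run is shorter than 15 min, so my reckoning puts the south run just under its ceiling of 25.0%.

**The forecast.** The forecast gives an exponent of 0.4 (0.27 to 0.55) and 22.3% (19.5% to 24.2%), citing “saturation in starting material”; its exponent is close to mine, and its share stands lower than the ceiling, which my reckoning nearly reaches.

**The result.** The flask gives an exponent of 0.32 and 24.8%, from this scheme:

    starting material ⇌ intermediate (1.002 min⁻¹, 0.2880 min⁻¹)
    intermediate + partner → target (0.5898 M⁻¹ min⁻¹)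
    2 partner ⇌ idle reagent dimer, settled at all times (3.140 M⁻¹)
    2 starting material ⇌ idle substrate dimer, settled at all times (3.740 M⁻¹)

**What ran when.** In the south run, starting material fed the intermediate while the intermediate took up partner to give target, and past the drain time of 12.3 min target stood at 24.8% at 15 min against the ceiling of 25.0%, with 0.632% of the partner charge unconverted. In the south-west run, with a drain time of 22.0 min, the same steps were still running at 15 min, where the reading leaves 29.2% of the partner charge unconverted.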